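Ester cleavage and two Wittig disconnections reduce the target to oleoyl chloride, a C10 dialdehyde and two C15 phosphonium salts, each derived from a 2,2,6-trimethylcyclohexanone and a C6 enynol. The oxygen-free ring is built rather than bought: its C2' methylene (beside the gem-dimethyl carbon C1') and its C3' methylene carry no substituent, so their bond is made as an alkene by ring-closing metathesis of an acyclic 1,7-dienone, 3,3,5-trimethylocta-1,7-dien-4-one, and saturated in the same pot. One operation gives the six-membered ring with the quaternary centre and the carbonyl needed to attach the polyene in place.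

Key step: step 3

Remark: carotenoid numbering is used (ring C1–C6, chain C7–C15, primes for the oxygen-free half). Compounds 7, 12 and 15 are taken as purchasable carotenoid intermediates. All polyene steps run under argon in dim light.

Step 1
Reactants: 1 2-methylpent-4-enal (racemic); 2 prenylmagnesium chloride
Product: 3 3,3,5-trimethylocta-1,7-dien-4-ol (racemic diastereomer mixture)
Conditions: THF, −78 °C to 0 °C; aq. NH4Cl
Reagents that add atoms: none
Why: Allylic Grignard addition through a six-membered SE2' transition state should bond the more substituted (γ) prenyl carbon to the aldehyde carbon and give the 1,1-dimethylallyl carbinol; both stereocentres form unselectively, which does not matter because both become sp2 later.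

Step 2
Reactants: 3 3,3,5-trimethylocta-1,7-dien-4-ol
Product: 4 3,3,5-trimethylocta-1,7-dien-4-one (racemic)
Conditions: Dess–Martin periodinane, CH2Cl2, 0 °C to rt
Reagents that add atoms: none
Why: Dess–Martin oxidation should convert the hindered secondary alcohol into the ketone under neutral conditions without touching the terminal alkenes, and the quaternary α-carbon prevents conjugation of the vinyl group.

Step 3
Reactants: 4 3,3,5-trimethylocta-1,7-dien-4-one
Product: 6 2,2,6-trimethylcyclohexan-1-one (racemic), via 2,2,6-trimethylcyclohex-3-en-1-one 5 (not isolated)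
Conditions: second-generation Grubbs catalyst RuCl2(=CHPh)(PCy3)(H2IMes) (2 mol%), ClCH2CH2Cl (0.01 M), 50 °C; then H2 (7 bar), 70 °C, same pot
Reagents that add atoms: none
Why: The ruthenium benzylidene should initiate at the unhindered allyl terminus (future C3'), and the resulting alkylidene adds across the neopentyl-type vinyl group on the quaternary carbon (future C2') through a ruthenacyclobutane whose cycloreversion releases ethylene and forms the C2'=C3' bond; under hydrogen the same ruthenium becomes a hydride that saturates this new cis-disubstituted alkene in the same pot. The closest known reaction type is ring-closing olefin metathesis of a 1,7-diene run in tandem with homogeneous ruthenium-hydride hydrogenation. The one ring closed is the six-membered carbocycle, by intramolecular [2+2] cycloaddition and cycloreversion of a metal alkylidene rather than by a polar or radical exo/endo closure. No stereocentre is created; the methyl-bearing carbon is racemic and becomes sp2 in step 6. The step needs cyclisation to outrun acyclic diene metathesis and allyl-to-propenyl isomerisation, which the gem-dimethyl group and the sp2 carbonyl in the tether (Thorpe–Ingold compression), high dilution and the quaternary carbon blocking alkene migration should secure; it also needs alkene over ketone hydrogenation, which the base-free ruthenium hydride and the doubly α-branched carbonyl should secure.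

Step 4
Reactants: 6 2,2,6-trimethylcyclohexan-1-one; 7 (2E)-3-methylpent-2-en-4-yn-1-ol
Product: 9 1-[(3E)-5-hydroxy-3-methylpent-3-en-1-yn-1-yl]-2,2,6-trimethylcyclohexan-1-ol (racemic diastereomer mixture), via dilithio enynol 8 (not isolated)
Conditions: 7 (1.2 equiv), n-BuLi (2.4 equiv), THF, −78 °C to 0 °C; then 6, −78 °C to rt; H2O
Reagents that add atoms: none
Why: 1,2-Addition of a lithium acetylide to the hindered ketone should win over enolisation because the acetylide is weakly basic, and the new tertiary carbinol centre forms as a mixture that step 6 erases.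

Step 5
Reactants: 9 1-[(3E)-5-hydroxy-3-methylpent-3-en-1-yn-1-yl]-2,2,6-trimethylcyclohexan-1-ol
Product: 10 1-[(1E,3E)-5-hydroxy-3-methylpenta-1,3-dien-1-yl]-2,2,6-trimethylcyclohexan-1-ol
Conditions: NaAlH2(OCH2CH2OMe)2 (Red-Al, 3 equiv), THF, 0 °C to rt; aq. KNaC4H4O6
Reagents that add atoms: none
Why: Alkoxide-directed trans-hydroalumination of the propargylic alcohol followed by protonolysis should give the (E)-alkene and leave the existing (E)-trisubstituted alkene untouched.

Step 6
Reactants: 10 1-[(1E,3E)-5-hydroxy-3-methylpenta-1,3-dien-1-yl]-2,2,6-trimethylcyclohexan-1-ol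
Product: 11 [(2E,4E)-3-methyl-5-(2,6,6-trimethylcyclohex-1-en-1-yl)penta-2,4-dien-1-yl]triphenylphosphonium bromide
Conditions: PPh3·HBr (1.1 equiv), MeOH, rt
Reagents that add atoms: triphenylphosphine hydrobromide, [Br-].[PH+](c1ccccc1)(c1ccccc1)c1ccccc1
Why: Acid-promoted ionisation of the tertiary bis-allylic alcohol with E1 loss of the ring proton at the methyl-bearing carbon should create the tetrasubstituted C5'=C6' alkene, and SN1-type capture of the pentadienyl cation by PPh3 at the primary terminus gives the fully conjugated all-E phosphonium salt as the thermodynamic sink.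

Step 7
Reactants: 11 the C15 phosphonium bromide; 12 (2E,4E,6E)-2,7-dimethylocta-2,4,6-trienedial
Product: 14 (2E,4E,6E,8E,10E,12E)-2,7,11-trimethyl-13-(2,6,6-trimethylcyclohex-1-en-1-yl)trideca-2,4,6,8,10,12-hexaenal (12'-apo-β-caroten-12'-al), via C15 ylide 13 (not isolated)
Conditions: 12 (2.5 equiv), NaOMe, MeOH/CH2Cl2, 0 °C to rt, slow addition of 11; then heptane, reflux (Z to E)
Reagents that add atoms: none
Why: Wittig olefination of the semi-stabilised allylic ylide with excess symmetrical dialdehyde should stop at the mono-adduct because the product is a longer, less electrophilic vinylogous aldehyde, and the new disubstituted double bond equilibrates thermally to E.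

Step 8
Reactants: 15 (4R,6R)-4-hydroxy-2,2,6-trimethylcyclohexan-1-one (actinol)
Product: 16 (4R,6R)-2,2,6-trimethyl-4-(triethylsilyloxy)cyclohexan-1-one
Conditions: Et3SiCl, imidazole, CH2Cl2, 0 °C to rt
Reagents that add atoms: chlorotriethylsilane, CC[Si](Cl)(CC)CC
Why: Imidazole-mediated O-silylation masks the only acidic proton before the organomagnesium step and leaves both stereocentres untouched.

Step 9
Reactants: 16 (4R,6R)-2,2,6-trimethyl-4-(triethylsilyloxy)cyclohexan-1-one; 7 (2E)-3-methylpent-2-en-4-yn-1-ol
Product: 18 (4R,6R)-1-[(3E)-5-hydroxy-3-methylpent-3-en-1-yn-1-yl]-2,2,6-trimethyl-4-(triethylsilyloxy)cyclohexan-1-ol (epimers at the new carbinol carbon), via bis(bromomagnesium) enynol 17 (not isolated)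
Conditions: 7 (1.5 equiv), EtMgBr (2.9 equiv), THF, 0 °C to 40 °C; then 16, rt to 40 °C; aq. NH4Cl
Reagents that add atoms: none
Why: Double deprotonation of 7 by EtMgBr gives the bromomagnesium alkoxide–acetylide, whose 1,2-addition (alkynyl Grignard addition) to the hindered ketone should leave the silyl ether intact because the excess of 7 leaves no free ethyl Grignard reagent; the silyloxy-bearing stereocentre is remote and unchanged, and the new carbinol centre is erased in step 11.

Step 10
Reactants: 18 the silylated acetylenic diol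
Product: 19 (4R,6R)-1-[(1E,3E)-5-hydroxy-3-methylpenta-1,3-dien-1-yl]-2,2,6-trimethyl-4-(triethylsilyloxy)cyclohexan-1-ol (epimers at the tertiary carbinol carbon)
Conditions: NaAlH2(OCH2CH2OMe)2 (Red-Al, 3 equiv), THF, 0 °C to rt; aq. KNaC4H4O6
Reagents that add atoms: none
Why: Alkoxide-directed trans-hydroalumination as in step 5 should give the (E)-alkene, and the triethylsilyl ether is stable to the aluminium hydride at this temperature.

Step 11
Reactants: 19 the silylated dienediol
Product: 20 [(2E,4E)-5-[(4R)-4-hydroxy-2,6,6-trimethylcyclohex-1-en-1-yl]-3-methylpenta-2,4-dien-1-yl]triphenylphosphonium bromide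
Conditions: PPh3·HBr (1.2 equiv), MeOH, rt
Reagents that add atoms: triphenylphosphine hydrobromide, [Br-].[PH+](c1ccccc1)(c1ccccc1)c1ccccc1
Why: The dehydrative phosphonium salt formation of step 6 should run together with acid-catalysed methanolysis of the triethylsilyl ether, while the secondary homoallylic C3 carbinol does not ionise and so keeps its R configuration.

Step 12
Reactants: 20 the (3R)-hydroxy C15 phosphonium bromide; 14 12'-apo-β-caroten-12'-al
Product: 22 (3R)-β,β-caroten-3-ol ((3R)-β-cryptoxanthin, all-E), via hydroxy C15 ylide 21 (not isolated)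
Conditions: NaOMe, MeOH/CH2Cl2, rt; then EtOH, reflux (Z to E), crystallisation
Reagents that add atoms: none
Why: Wittig olefination of the allylic ylide with the polyenal should form the last chain double bond, thermal equilibration and crystallisation favour the all-E isomer, and the C3 stereocentre is not involved.

Step 13
Reactants: 22 (3R)-β-cryptoxanthin; 23 oleoyl chloride ((9Z)-octadec-9-enoyl chloride, high-purity grade)
Product: 24 (3R)-β,β-caroten-3-yl (9Z)-octadec-9-enoate (target, CNP0152321.1)
Conditions: pyridine, DMAP (cat.), CH2Cl2, 0 °C to rt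
Reagents that add atoms: none
Why: DMAP-catalysed O-acylation (nucleophilic acyl substitution) of the only hydroxyl group does not break the C3–O bond, so the R configuration is retained, and the Z-alkene of the acyl chain is untouched.

Compound list
1 | 2-methylpent-4-enal (racemic) | C=CCC(C)C=O | starting material
2 | prenylmagnesium chloride (3-methylbut-2-en-1-ylmagnesium chloride, THF solution) | CC(C)=CC[Mg]Cl | starting material
3 | 3,3,5-trimethylocta-1,7-dien-4-ol (racemic diastereomer mixture) | C=CCC(C)C(O)C(C)(C)C=C | intermediate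
4 | 3,3,5-trimethylocta-1,7-dien-4-one (racemic) | C=CCC(C)C(=O)C(C)(C)C=C | intermediate
5 | 2,2,6-trimethylcyclohex-3-en-1-one (racemic, not isolated) | CC1CC=CC(C)(C)C1=O | intermediate
6 | 2,2,6-trimethylcyclohexan-1-one (racemic) | CC1CCCC(C)(C)C1=O | intermediate
7 | (2E)-3-methylpent-2-en-4-yn-1-ol | C#C/C(C)=C/CO | starting material
8 | dilithio derivative of 7 (lithium alkoxide and lithium acetylide, not isolated) | [Li]C#C/C(C)=C/CO[Li] | intermediate
9 | 1-[(3E)-5-hydroxy-3-methylpent-3-en-1-yn-1-yl]-2,2,6-trimethylcyclohexan-1-ol (racemic diastereomer mixture) | CC1CCCC(C)(C)C1(O)C#C/C(C)=C/CO | intermediate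
10 | 1-[(1E,3E)-5-hydroxy-3-methylpenta-1,3-dien-1-yl]-2,2,6-trimethylcyclohexan-1-ol (racemic diastereomer mixture) | CC1CCCC(C)(C)C1(O)/C=C/C(C)=C/CO | intermediate
11 | [(2E,4E)-3-methyl-5-(2,6,6-trimethylcyclohex-1-en-1-yl)penta-2,4-dien-1-yl]triphenylphosphonium bromide | CC1=C(/C=C/C(C)=C/C[P+](c2ccccc2)(c2ccccc2)c2ccccc2)C(C)(C)CCC1.[Br-] | intermediate
12 | (2E,4E,6E)-2,7-dimethylocta-2,4,6-trienedial | O=C/C(C)=C/C=C/C=C(C)/C=O | starting material
13 | C15 ylide from 11 (triphenylphosphorane, not isolated) | CC1=C(/C=C/C(C)=C/C=P(c2ccccc2)(c2ccccc2)c2ccccc2)C(C)(C)CCC1 | intermediate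
14 | 12'-apo-β-caroten-12'-al, all-E | CC1=C(/C=C/C(C)=C/C=C/C(C)=C/C=C/C=C(C)/C=O)C(C)(C)CCC1 | intermediate
15 | (4R,6R)-4-hydroxy-2,2,6-trimethylcyclohexan-1-one (actinol) | O[C@@H]1C[C@@H](C)C(=O)C(C)(C)C1 | starting material
16 | (4R,6R)-2,2,6-trimethyl-4-(triethylsilyloxy)cyclohexan-1-one | CC[Si](CC)(CC)O[C@@H]1C[C@@H](C)C(=O)C(C)(C)C1 | intermediate
17 | bis(bromomagnesium) derivative of 7 (bromomagnesium alkoxide and alkynylmagnesium bromide, not isolated) | Br[Mg]C#C/C(C)=C/CO[Mg]Br | intermediate
18 | (4R,6R)-1-[(3E)-5-hydroxy-3-methylpent-3-en-1-yn-1-yl]-2,2,6-trimethyl-4-(triethylsilyloxy)cyclohexan-1-ol (epimers at the new carbinol carbon) | CC[Si](CC)(CC)O[C@@H]1C[C@@H](C)C(O)(C#C/C(C)=C/CO)C(C)(C)C1 | intermediate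
19 | (4R,6R)-1-[(1E,3E)-5-hydroxy-3-methylpenta-1,3-dien-1-yl]-2,2,6-trimethyl-4-(triethylsilyloxy)cyclohexan-1-ol (epimers at the tertiary carbinol carbon) | CC[Si](CC)(CC)O[C@@H]1C[C@@H](C)C(O)(/C=C/C(C)=C/CO)C(C)(C)C1 | intermediate
20 | [(2E,4E)-5-[(4R)-4-hydroxy-2,6,6-trimethylcyclohex-1-en-1-yl]-3-methylpenta-2,4-dien-1-yl]triphenylphosphonium bromide | O[C@@H]1CC(C)=C(/C=C/C(C)=C/C[P+](c2ccccc2)(c2ccccc2)c2ccccc2)C(C)(C)C1.[Br-] | intermediate
21 | (3R)-hydroxy C15 ylide from 20 (triphenylphosphorane, not isolated) | O[C@@H]1CC(C)=C(/C=C/C(C)=C/C=P(c2ccccc2)(c2ccccc2)c2ccccc2)C(C)(C)C1 | intermediate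
22 | (3R)-β,β-caroten-3-ol ((3R)-β-cryptoxanthin, all-E) | O[C@@H]1CC(C)=C(/C=C/C(C)=C/C=C/C(C)=C/C=C/C=C(C)/C=C/C=C(C)/C=C/C2=C(C)CCCC2(C)C)C(C)(C)C1 | intermediate
23 | oleoyl chloride ((9Z)-octadec-9-enoyl chloride) | CCCCCCCC/C=C\CCCCCCCC(Cl)=O | starting material
24 | (3R)-β,β-caroten-3-yl (9Z)-octadec-9-enoate (β-cryptoxanthin oleate, CNP0152321.1) | CCCCCCCC/C=C\CCCCCCCC(=O)O[C@@H]1CC(C)=C(/C=C/C(C)=C/C=C/C(C)=C/C=C/C=C(C)/C=C/C=C(C)/C=C/C2=C(C)CCCC2(C)C)C(C)(C)C1 | target

Total step count: 13
Longest linear sequence: 9 steps (steps 1–7, 12 and 13, from 2-methylpent-4-enal)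

Steps most likely to fail

Step 3. Ring closure onto the neopentyl-type vinyl group may be slow, so that acyclic diene metathesis oligomerisation and ruthenium-hydride isomerisation of the allyl terminus (leading to ring-contracted material) outrun cyclisation. The fallback closes the same C2'–C3' bond before the quaternary centre exists; it sets out from 1 and comes back at 6. Compound 1 would be treated with crotylmagnesium chloride (γ-addition) to give 3,5-dimethylocta-1,7-dien-4-ol F1. Dess–Martin oxidation would give 3,5-dimethylocta-1,7-dien-4-one F2. Tandem ring-closing metathesis–hydrogenation, now onto an unhindered secondary allylic vinyl group, should give 2,6-dimethylcyclohex-3-en-1-one F3 in the flask and then 2,6-dimethylcyclohexan-1-one F4. Deprotonation with LiN(i-Pr)2 and methylation with MeI in THF at −78 °C should then install the second methyl group and give 6.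

Step 7. The symmetrical dialdehyde may react at both ends (giving β-carotene) or the mono-adduct may be hard to separate from excess dialdehyde. The fallback moves the statistical event to the cheap, recyclable component; it sets out from 12 and comes back at 14. Compound 12 would be mono-acetalised with 2,2-dimethylpropane-1,3-diol (p-TsOH cat., toluene) to (2E,4E,6E)-7-(5,5-dimethyl-1,3-dioxan-2-yl)-2-methylocta-2,4,6-trienal F5, with bis-acetal and unreacted 12 recycled. Wittig reaction of F5 with ylide 13 (from 11, NaOMe) should give the C25 neopentyl glycol acetal F6, which cannot olefinate twice. Mild aqueous acid (dilute H2SO4, acetone/water) would release 14.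

Step 6. The one-pot dehydration and phosphonium salt formation may take the wrong elimination path (retro-type exocyclic dienes) or scramble the C9 double-bond geometry. The fallback makes the ring alkene as an enol triflate instead; it sets out from 6 (with 7) and comes back at 11. Ketone 6 would be converted with LiN(i-Pr)2 and PhNTf2 into 2,6,6-trimethylcyclohex-1-en-1-yl trifluoromethanesulfonate F7. Enynol 7 would be hydrostannylated (Bu3SnH, PdCl2(PPh3)2 cat.) to (2E,4E)-3-methyl-5-(tributylstannyl)penta-2,4-dien-1-ol F8. Stille coupling of F7 and F8 (Pd2(dba)3, AsPh3, N-methylpyrrolidone, 50 °C) should give (2E,4E)-3-methyl-5-(2,6,6-trimethylcyclohex-1-en-1-yl)penta-2,4-dien-1-ol F9. Treatment of F9 with PPh3·HBr in MeOH would then give 11 without any tertiary alcohol dehydration.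

Further compounds
F1 | step 3 | 3,5-dimethylocta-1,7-dien-4-ol (racemic diastereomer mixture) | C=CCC(C)C(O)C(C)C=C
F2 | step 3 | 3,5-dimethylocta-1,7-dien-4-one | C=CCC(C)C(=O)C(C)C=C
F3 | step 3 | 2,6-dimethylcyclohex-3-en-1-one (not isolated) | CC1CC=CC(C)C1=O
F4 | step 3 | 2,6-dimethylcyclohexan-1-one | CC1CCCC(C)C1=O
F5 | step 7 | (2E,4E,6E)-7-(5,5-dimethyl-1,3-dioxan-2-yl)-2-methylocta-2,4,6-trienal | O=C/C(C)=C/C=C/C=C(C)/C1OCC(C)(C)CO1
F6 | step 7 | 12'-apo-β-caroten-12'-al 5,5-dimethyl-1,3-dioxane acetal, all-E | CC1=C(/C=C/C(C)=C/C=C/C(C)=C/C=C/C=C(C)/C2OCC(C)(C)CO2)C(C)(C)CCC1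
F7 | step 6 | 2,6,6-trimethylcyclohex-1-en-1-yl trifluoromethanesulfonate | CC1=C(OS(=O)(=O)C(F)(F)F)C(C)(C)CCC1
F8 | step 6 | (2E,4E)-3-methyl-5-(tributylstannyl)penta-2,4-dien-1-ol | CCCC[Sn](CCCC)(CCCC)/C=C/C(C)=C/CO
F9 | step 6 | (2E,4E)-3-methyl-5-(2,6,6-trimethylcyclohex-1-en-1-yl)penta-2,4-dien-1-ol | CC1=C(/C=C/C(C)=C/CO)C(C)(C)CCC1
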